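**Retrosynthetic overview**
- The last bond made is the C3–O acyl bond: (3R)-β-cryptoxanthin is esterified with palmitoleic acid (Steglich).
- The C7=C8 alkene is cut by a Julia–Kocienski olefination between a C10 ring A phenyltetrazolyl sulfone (C1–C7) and commercial β-apo-8'-carotenal, which already holds ring B and the all-E chain C8–C7'.
- The strategy rests on ring A: the C3 carbinol is homoallylic to the C5=C6 alkene (C3–C4–C5=C6, C6 bearing C7), so C3–OH with C4H2 is the retron of a 3,4-oxide of the C3=C4/C5=C6 diene; ethyl safranate is that diene, with C1–C6, the three methyl groups and C7 (as the ester) in place.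
- C3 is set by enantioselective manganese–salen epoxidation of the cis C3=C4 alkene; the C4–O bond is then removed by palladium/formate hydrogenolysis.
- No ring is constructed: ring A comes from ethyl safranate and ring B from the apocarotenal; only the transient oxirane is closed (step 1) and opened (step 2).

Key step: step 1

Assumption: commercial ethyl safranate is taken as the 1,3-diene isomer after fractional distillation from its double-bond isomers; carotenoid numbering is used for ring A (ester carbon = C7), and steps 7–9 are run under argon in subdued light.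

**Step 1**
Reactants: 1 ethyl safranate (ethyl 2,6,6-trimethylcyclohexa-1,3-diene-1-carboxylate)
Product: 2 ethyl (1R,6S)-2,4,4-trimethyl-7-oxabicyclo[4.1.0]hept-2-ene-3-carboxylate (the (3S,4R)-3,4-oxide in carotenoid numbering, cis-fused)
Conditions: (R,R)-N,N'-bis(3,5-di-tert-butylsalicylidene)-1,2-cyclohexanediaminomanganese chloride (trivalent manganese, 4 mol%), 4-phenylpyridine N-oxide (20 mol%), aq NaOCl (pH 11.3, Na2HPO4/NaOH), CH2Cl2, 0 °C; chromatography on Et3N-deactivated silica
Reagents that add atoms: sodium hypochlorite, [Na+].[O-]Cl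
Why: The chloro complex of trivalent manganese is oxidised by NaOCl to an oxo species of pentavalent manganese, which transfers oxygen stepwise: the first C–O bond forms at C3, the alkene end remote from C5=C6, and leaves a radical at C4 that is allylic and delocalised towards the ester. Collapse of that radical onto oxygen closes the oxirane (3-exo closure, necessarily cis-fused on the six-membered ring); this sacrificial oxirane is the only ring formed and no ring of the target is closed. The closest known reaction type is the Jacobsen–Katsuki epoxidation of cis-disubstituted alkenes conjugated to an aryl, alkenyl or alkynyl group, a class that includes cyclic 1,3-dienes and dienoates. C3 and C4 are set together by the twofold-symmetric diamine backbone and the tert-butyl groups of the ligand, which impose a side-on approach in which the sp2-flanked end (C4) and the sp3-flanked end (C3) of the alkene are told apart; by analogy with indene and 2,2-dimethylchromene the (R,R)-complex is expected to give the (3S,4R)-oxide, the absolute configuration of the first batch should be confirmed by Mosher ester analysis of 3, and the (S,S)-complex is used instead should the sense prove opposite. The step needs site and enantiofacial selectivity: the first comes from the substrate, since C5=C6 is tetrasubstituted, ester-deactivated and shielded by the gem-dimethyl carbon C1 while C3=C4 is the electron-richer, unhindered cis alkene, and the second comes from the catalyst.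

**Step 2**
Reactants: 2 ethyl (1R,6S)-2,4,4-trimethyl-7-oxabicyclo[4.1.0]hept-2-ene-3-carboxylate
Product: 3 ethyl (4R)-4-hydroxy-2,6,6-trimethylcyclohex-1-ene-1-carboxylate
Conditions: Pd2(dba)3·CHCl3 (2.5 mol%, zerovalent palladium), PBu3 (5 mol%), HCO2H (5 equiv), Et3N (2 equiv), 1,4-dioxane, rt
Reagents that add atoms: none
Why: Palladium-catalysed formate hydrogenolysis of a γ,δ-epoxy-α,β-unsaturated ester (reductive variant of the Tsuji–Trost reaction): zerovalent palladium opens the allylic C4–O bond to a π-allyl complex over C4–C5–C6, the bound formate loses CO2, and the hydride goes to C4, the terminus remote from the ester, so the conjugated C5=C6 alkene returns while the C3–O bond and its configuration are untouched (the descriptor changes from S to R only because C4 loses its oxygen).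

**Step 3**
Reactants: 3 ethyl (4R)-4-hydroxy-2,6,6-trimethylcyclohex-1-ene-1-carboxylate
Product: 4 ethyl (4R)-4-[(tert-butyldimethylsilyl)oxy]-2,6,6-trimethylcyclohex-1-ene-1-carboxylate
Conditions: TBSCl, imidazole, DMF, rt
Reagents that add atoms: tert-butyldimethylsilyl chloride, CC(C)(C)[Si](C)(C)Cl
Why: Standard imidazole-promoted silylation of an unhindered secondary alcohol; it masks the carbinol against hydride, Mitsunobu and strong base in steps 4, 5 and 7.

**Step 4**
Reactants: 4 ethyl (4R)-4-[(tert-butyldimethylsilyl)oxy]-2,6,6-trimethylcyclohex-1-ene-1-carboxylate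
Product: 5 [(4R)-4-[(tert-butyldimethylsilyl)oxy]-2,6,6-trimethylcyclohex-1-en-1-yl]methanol
Conditions: i-Bu2AlH (2.5 equiv), CH2Cl2, −78 → 0 °C; aq KNaC4H4O6 (potassium sodium tartrate) work-up
Reagents that add atoms: none
Why: Aluminium hydride reduction of a conjugated ester to the primary allylic alcohol (1,2-reduction); the silyl ether and the tetrasubstituted alkene are inert.

**Step 5**
Reactants: 5 [(4R)-4-[(tert-butyldimethylsilyl)oxy]-2,6,6-trimethylcyclohex-1-en-1-yl]methanol
Product: 6 5-({[(4R)-4-[(tert-butyldimethylsilyl)oxy]-2,6,6-trimethylcyclohex-1-en-1-yl]methyl}sulfanyl)-1-phenyl-1H-tetrazole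
Conditions: 1-phenyl-1H-tetrazole-5-thiol, PPh3, DIAD, THF, 0 °C → rt
Reagents that add atoms: 1-phenyl-1H-tetrazole-5-thiol, Sc1nnnn1-c1ccccc1
Why: Mitsunobu thioetherification of a primary allylic alcohol with an acidic heteroaryl thiol; SN2' attack is blocked because the γ-carbon C5 is fully substituted, and no stereocentre is involved.

**Step 6**
Reactants: 6 5-({[(4R)-4-[(tert-butyldimethylsilyl)oxy]-2,6,6-trimethylcyclohex-1-en-1-yl]methyl}sulfanyl)-1-phenyl-1H-tetrazole
Product: 7 5-({[(4R)-4-[(tert-butyldimethylsilyl)oxy]-2,6,6-trimethylcyclohex-1-en-1-yl]methyl}sulfonyl)-1-phenyl-1H-tetrazole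
Conditions: (NH4)6Mo7O24·4H2O (10 mol%), 30% aq H2O2, EtOH, 0 °C → rt
Reagents that add atoms: hydrogen peroxide, OO
Why: Molybdate-catalysed peroxide oxidation of a sulfide to the sulfone, which is chemoselective for sulfur over the tetrasubstituted alkene and leaves the silyl ether intact.

**Step 7**
Reactants: 7 5-({[(4R)-4-[(tert-butyldimethylsilyl)oxy]-2,6,6-trimethylcyclohex-1-en-1-yl]methyl}sulfonyl)-1-phenyl-1H-tetrazole; 8 β-apo-8'-carotenal (all-E)
Product: 10 (3R)-3-[(tert-butyldimethylsilyl)oxy]-β,β-carotene (all-E; O-silyl β-cryptoxanthin), via 7Z silyl ether 9 (not isolated)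
Conditions: 7, KN(SiMe3)2, THF, −78 °C; then 8, −78 °C → rt; crude product in heptane, 90 °C, argon, dark; crystallisation
Reagents that add atoms: none
Why: Julia–Kocienski olefination: the potassium salt of the allylic sulfone adds to the aldehyde carbon (C8), Smiles transfer of the phenyltetrazolyl group and loss of SO2 and tetrazololate form C7=C8, and because a 7Z bond next to the trimethylcyclohexene ring is the sterically hindered cis arrangement, the thermal equilibration should take the 7Z material formed alongside to the 7E isomer, with crystallisation selecting the all-E compound.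

**Step 8**
Reactants: 10 (3R)-3-[(tert-butyldimethylsilyl)oxy]-β,β-carotene
Product: 11 (3R)-β-cryptoxanthin ((3R)-β,β-caroten-3-ol, all-E)
Conditions: Bu4NF, THF, 0 °C → rt, argon, dark; crystallisation
Reagents that add atoms: none
Why: Fluoride-induced desilylation (formation of the strong Si–F bond) under non-acidic conditions that the polyene tolerates; C3 is not involved.

**Step 9**
Reactants: 11 (3R)-β-cryptoxanthin; 12 palmitoleic acid ((9Z)-hexadec-9-enoic acid)
Product: 13 (3R)-β,β-caroten-3-yl (9Z)-hexadec-9-enoate (CNP0382087.1)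
Conditions: DCC, DMAP (cat.), CH2Cl2, rt, argon, dark
Reagents that add atoms: none
Why: Steglich esterification through the O-acylisourea and the acylpyridinium ion; the acyl C–O bond is formed, so C3 keeps its R configuration, and the Z alkene of the acid and the polyene are not touched under these neutral conditions.

**Compound list**
1 | ethyl safranate (ethyl 2,6,6-trimethylcyclohexa-1,3-diene-1-carboxylate) | CCOC(=O)C1=C(C)C=CCC1(C)C | starting material
2 | ethyl (1R,6S)-2,4,4-trimethyl-7-oxabicyclo[4.1.0]hept-2-ene-3-carboxylate | CCOC(=O)C1=C(C)[C@H]2O[C@H]2CC1(C)C | intermediate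
3 | ethyl (4R)-4-hydroxy-2,6,6-trimethylcyclohex-1-ene-1-carboxylate | CCOC(=O)C1=C(C)C[C@@H](O)CC1(C)C | intermediate
4 | ethyl (4R)-4-[(tert-butyldimethylsilyl)oxy]-2,6,6-trimethylcyclohex-1-ene-1-carboxylate | CCOC(=O)C1=C(C)C[C@@H](O[Si](C)(C)C(C)(C)C)CC1(C)C | intermediate
5 | [(4R)-4-[(tert-butyldimethylsilyl)oxy]-2,6,6-trimethylcyclohex-1-en-1-yl]methanol | OCC1=C(C)C[C@@H](O[Si](C)(C)C(C)(C)C)CC1(C)C | intermediate
6 | 5-({[(4R)-4-[(tert-butyldimethylsilyl)oxy]-2,6,6-trimethylcyclohex-1-en-1-yl]methyl}sulfanyl)-1-phenyl-1H-tetrazole | c1ccccc1-n1nnnc1SCC1=C(C)C[C@@H](O[Si](C)(C)C(C)(C)C)CC1(C)C | intermediate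
7 | 5-({[(4R)-4-[(tert-butyldimethylsilyl)oxy]-2,6,6-trimethylcyclohex-1-en-1-yl]methyl}sulfonyl)-1-phenyl-1H-tetrazole | O=S(=O)(CC1=C(C)C[C@@H](O[Si](C)(C)C(C)(C)C)CC1(C)C)c1nnnn1-c1ccccc1 | intermediate
8 | β-apo-8'-carotenal (all-E) | O=C/C(C)=C/C=C/C(C)=C/C=C/C=C(C)/C=C/C=C(C)/C=C/C1=C(C)CCCC1(C)C | starting material
9 | (3R,7Z)-3-[(tert-butyldimethylsilyl)oxy]-β,β-carotene (7Z isomer of 10, formed alongside it) | CC(C)(C)[Si](C)(C)O[C@@H]1CC(C)=C(\C=C/C(C)=C/C=C/C(C)=C/C=C/C=C(C)/C=C/C=C(C)/C=C/C2=C(C)CCCC2(C)C)C(C)(C)C1 | intermediate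
10 | (3R)-3-[(tert-butyldimethylsilyl)oxy]-β,β-carotene (all-E) | CC(C)(C)[Si](C)(C)O[C@@H]1CC(C)=C(/C=C/C(C)=C/C=C/C(C)=C/C=C/C=C(C)/C=C/C=C(C)/C=C/C2=C(C)CCCC2(C)C)C(C)(C)C1 | intermediate
11 | (3R)-β-cryptoxanthin | O[C@@H]1CC(C)=C(/C=C/C(C)=C/C=C/C(C)=C/C=C/C=C(C)/C=C/C=C(C)/C=C/C2=C(C)CCCC2(C)C)C(C)(C)C1 | intermediate
12 | palmitoleic acid | CCCCCC/C=C\CCCCCCCC(=O)O | starting material
13 | (3R)-β,β-caroten-3-yl (9Z)-hexadec-9-enoate | CCCCCC/C=C\CCCCCCCC(=O)O[C@@H]1CC(C)=C(/C=C/C(C)=C/C=C/C(C)=C/C=C/C=C(C)/C=C/C=C(C)/C=C/C2=C(C)CCCC2(C)C)C(C)(C)C1 | target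

**Step count**
Total steps: 9. Longest linear sequence: 9 steps (1 → 13); compounds 8 and 12 are bought and enter in steps 7 and 9.

**Steps most likely to fail**

Step 1. What may go wrong: the catalyst may not tell the two faces of C3=C4 apart well enough, or the acid-labile vinyl oxide may be lost through allylic over-oxidation at C2 or on isolation. The fallback replaces asymmetric catalysis by resolution. It sets out from 1: buffered mCPBA (NaHCO3, CH2Cl2, 0 °C) should epoxidise the same electron-richer C3=C4 bond to racemic ethyl 2,4,4-trimethyl-7-oxabicyclo[4.1.0]hept-2-ene-3-carboxylate F1. The hydrogenolysis conditions of step 2 then give racemic ethyl 4-hydroxy-2,6,6-trimethylcyclohex-1-ene-1-carboxylate F2. Acylation with vinyl acetate and Candida antarctica lipase B (MTBE, 30 °C) is run to about half conversion. By the empirical size rule for lipase acylation of secondary alcohols (CH2–CMe2 arm large, CH2–C(Me)= arm medium) it is expected to convert the R enantiomer into ethyl (4R)-4-acetoxy-2,6,6-trimethylcyclohex-1-ene-1-carboxylate F3 and leave ethyl (4S)-4-hydroxy-2,6,6-trimethylcyclohex-1-ene-1-carboxylate F4, which is separated. K2CO3 in MeOH removes the acetate of F3 while the hindered ring ester stays, and the route is rejoined at 3.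

Step 2. What may go wrong: zerovalent palladium may fail to ionise the C4–O bond because the C5=C6 alkene it must bind is tetrasubstituted; the π-allyl alkoxide may undergo β-hydride elimination to a dienol and then a ketone; or hydride may be delivered to C6 with loss of conjugation. The fallback uses nucleophilic opening and radical reduction in place of π-allyl chemistry. It sets out from 2: sodium benzeneselenolate (from (PhSe)2 and NaBH4, EtOH, 0 °C) should open the oxirane at the activated allylic carbon C4 with inversion to give ethyl (3S,4S)-4-hydroxy-2,6,6-trimethyl-3-(phenylselanyl)cyclohex-1-ene-1-carboxylate F5. Bu3SnH with AIBN (toluene, 80 °C) then replaces selenium by hydrogen at C4, the less hindered terminus of the allyl radical, and the route is rejoined at 3 with C3 untouched.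

Step 7. What may go wrong: the hindered allylic sulfonyl anion may add slowly to the polyenal, so that self-condensation of the sulfone or base-induced degradation of the aldehyde competes, or the elimination may give an isomer mixture that does not converge on the all-E compound. The fallback uses a phosphorus ylide in place of the sulfone. It sets out from 5: an Appel reaction (CBr4, PPh3, CH2Cl2, 0 °C) should give tert-butyl{[(1R)-4-(bromomethyl)-3,5,5-trimethylcyclohex-3-en-1-yl]oxy}dimethylsilane F6. PPh3 in toluene at 60 °C converts it into {[(4R)-4-[(tert-butyldimethylsilyl)oxy]-2,6,6-trimethylcyclohex-1-en-1-yl]methyl}triphenylphosphonium bromide F7. Its ylide (n-BuLi, THF, −78 °C) undergoes a Wittig reaction with 8; the thermal equilibration of step 7 converts the 9 formed alongside, and the route is rejoined at 10.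

**Further compounds**
F1 | step 1 | racemic ethyl 2,4,4-trimethyl-7-oxabicyclo[4.1.0]hept-2-ene-3-carboxylate (cis-fused) | CCOC(=O)C1=C(C)C2OC2CC1(C)C
F2 | step 1 | racemic ethyl 4-hydroxy-2,6,6-trimethylcyclohex-1-ene-1-carboxylate | CCOC(=O)C1=C(C)CC(O)CC1(C)C
F3 | step 1 | ethyl (4R)-4-acetoxy-2,6,6-trimethylcyclohex-1-ene-1-carboxylate | CCOC(=O)C1=C(C)C[C@@H](OC(C)=O)CC1(C)C
F4 | step 1 | ethyl (4S)-4-hydroxy-2,6,6-trimethylcyclohex-1-ene-1-carboxylate | CCOC(=O)C1=C(C)C[C@H](O)CC1(C)C
F5 | step 2 | ethyl (3S,4S)-4-hydroxy-2,6,6-trimethyl-3-(phenylselanyl)cyclohex-1-ene-1-carboxylate | CCOC(=O)C1=C(C)[C@H]([Se]c2ccccc2)[C@@H](O)CC1(C)C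
F6 | step 7 | tert-butyl{[(1R)-4-(bromomethyl)-3,5,5-trimethylcyclohex-3-en-1-yl]oxy}dimethylsilane | BrCC1=C(C)C[C@@H](O[Si](C)(C)C(C)(C)C)CC1(C)C
F7 | step 7 | {[(4R)-4-[(tert-butyldimethylsilyl)oxy]-2,6,6-trimethylcyclohex-1-en-1-yl]methyl}triphenylphosphonium bromide | [Br-].C(C1=C(C)C[C@@H](O[Si](C)(C)C(C)(C)C)CC1(C)C)[P+](c1ccccc1)(c1ccccc1)c1ccccc1
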